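The data are calculated on assumed constants; scatter was added.

The easy step is to see Z as a tank with two drains in parallel. The drain into G runs as Z times J, which with J held steady is a pseudo-first-order drain, while the drain into D runs as the square of Z. Writing z for Z as a fraction of its charge, the two drains match at a crossover fraction x, and the share of lost Z that becomes G at any moment is x over x plus z. This x is the ratio of J charge to Z charge, times a ratio c of the two drain constants.

| flask | Z | J | remark | time |
|---|---|---|---|---|
| alpha | 1 M | 1.5 M | run made earlier |  |
| Friday's | 1.0 M | 2.50 M |  | 5.0 h |
| Saturday's | 1.0 M | 1.20 M |  | 20 h |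

- alpha (time / h: G / %, Z / %): 2.00: 11, 63; 4.00: 18, 45; 6.00: 22, 35; 8.00: 30, 29; 10.0: 29, 23

(scatter of a reading: 2 percentage points)

- in percentages every species weighs as the Z in it: one D or L counts as two
- steps that have been proposed: 2 Z -> D; Z -> E; 2 Z -> L; Z + J <-> G

1. which one finishes higher in amount of G, in percent of the Z charged ("neither" within 2 percentage points) (Friday's / Saturday's / neither)
2. amount of G at the end, in percent of the Z charged, Friday's
3. amount of G at the end, in percent of the Z charged, Saturday's

I leave E, L and the way back out of my reckoning. At alpha's last reading, G over Z lost gives a share of 0.377, and with z taken midway between its ends the crossover is 0.372. Taking J at its charge less half of the G made gives c = 0.274, the crossover ratio. Alpha's fall of z then sets the square drain at 0.174 h⁻¹.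

For Friday's, the crossover is 0.646, and the integrated drains leave z at 34.3 %. In this reckoning the share runs from its starting value to a larger end value, so my estimate of Friday's G lies between 25.8 % and 42.9 %. Averaging the share over the fall of z tightens this to 32.9 %. For Saturday's, the crossover 0.289 leaves z at 11.5 % and gives G 33.6 %. The two differ by 0.70 percentage points, inside the margin, so I commit to neither.

The forecast says Friday's, with 33 % (29 % to 38 %) and 30 % (24 % to 35 %), expecting that “any reverse step erodes G”; its Friday's value stands inside my bracket.

The flask gives 34.1 % for Friday's, inside the bracket, and 33.4 % for Saturday's, so the answer is neither.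

    2 Z → D (k = 0.00146 M⁻¹ min⁻¹)
    Z → E (k = 5.47 × 10⁻⁵ min⁻¹)
    2 Z → L (k = 3.70 × 10⁻⁶ M⁻¹ min⁻¹)
    Z + J ⇌ G (K = 35.8 M⁻¹, k = 8.56 × 10⁻⁴ M⁻¹ min⁻¹)

Struck from Friday's run, the step into D lifts G from 34.1 % to 43.5 %, and left for ten times the time, Friday's G reaches 58.5 %. So Friday's G stands where it does because of the step into D and the length of the run acting together, and each of the two is a part of the reason. On the neighbour of Friday's charged with 0.25 M of Z, the same c gives a crossover of 2.70, then z 47.8 % and G 41.1 %; the computed neighbour ends with Z at 45.4 % and G at 42.7 %.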